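**Plan**

Numbering: naphthalene C1–C8a (C1 carries CH3, C2 the ketone); ring B C1'–C6' (C1' carries the ketone, C6' the CH2, called C7'); pyranone O1''–C6''.
Retrosynthesis, in order: the four O–CH3 bonds and the C5/C8 quinone level of ring A; the lactone bond O1''–C2'' (acylketene masked as a dioxinone); C5''–C6''; the ketone–C1' bond; C1–C8a and C2–C3 of ring C.
Forward: methyl 3,5-dimethoxyphenylacetate is used twice. One portion gains a third oxygen and becomes ring A, onto which ring C is closed; the second portion is acylated by the resulting naphthoic acid as ring B. The chain is then lengthened with the dioxinone, the pyranone closes, ring A is oxidised to the quinone and the ethers are cleaved.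
Enabling feature: the pyranone O1''–C6'' is the enol lactone of a 3,5-dioxo acid whose C6'' carbonyl oxygen lies six atoms from the carboxyl carbon C2''. C6'' hangs on C7', a CH2 acidified by both ring B and C6'', so a neutral thermal lactonisation suits it.
Stereochemistry: the target has no stereocentre and no configured double bond; nothing has to be controlled.

Key step: step 11

Remark: methyl 3,5-dimethoxyphenylacetate, allyl acetoacetate and 2,2,6-trimethyl-4H-1,3-dioxin-4-one are taken as purchased; all phenols travel as methyl ethers up to the last step.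

**Route**

Step 1
Reactants: 1 methyl 2-(3,5-dimethoxyphenyl)acetate
Product: 3 methyl 2-(2-formyl-3,5-dimethoxyphenyl)acetate, via iminium chloride 2 (not isolated)
Conditions: POCl3, DMF, 0 °C to 70 °C; then aq. NaOAc
Reagents that add atoms: N,N-dimethylformamide CN(C)C=O; water O
Why: Vilsmeier–Haack formylation, in which the chloroiminium ion attacks C2 of the ring (para to one methoxy group, ortho to the other, and less crowded than C4 between the two methoxy groups) and the iminium salt is hydrolysed on work-up.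

Step 2
Reactants: 3 methyl 2-(2-formyl-3,5-dimethoxyphenyl)acetate
Product: 5 methyl 2-(2-hydroxy-3,5-dimethoxyphenyl)acetate, via aryl formate 4 (not isolated)
Conditions: mCPBA, CH2Cl2, 0 °C to rt; then K2CO3, MeOH, rt, under N2
Reagents that add atoms: 3-chloroperoxybenzoic acid O=C(OO)c1cccc(Cl)c1
Why: Dakin-type Baeyer–Villiger oxidation, in which the electron-rich aryl group migrates in preference to hydride and mild methanolysis of the formate frees the phenol without touching the methyl ester.

Step 3
Reactants: 5 methyl 2-(2-hydroxy-3,5-dimethoxyphenyl)acetate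
Product: 7 2-(2,3,5-trimethoxyphenyl)acetic acid, via methyl ester 6 (not isolated)
Conditions: MeI, K2CO3, acetone, reflux, under N2; then NaOH, H2O/MeOH, 60 °C; then HCl
Reagents that add atoms: iodomethane CI; sodium hydroxide [Na+].[OH-]
Why: Williamson O-methylation of the phenoxide followed by saponification of the unhindered aliphatic ester in the same flask, carbonate being too weak a base to deprotonate the arylacetate CH2 and cause C-methylation.

Step 4
Reactants: 7 2-(2,3,5-trimethoxyphenyl)acetic acid; 8 prop-2-en-1-yl 3-oxobutanoate (allyl acetoacetate)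
Product: 10 prop-2-en-1-yl 2-acetyl-3-oxo-4-(2,3,5-trimethoxyphenyl)butanoate, via acid chloride 9 (not isolated)
Conditions: (COCl)2, cat. DMF, CH2Cl2, 0 °C to rt; then 8, MgCl2, pyridine, CH2Cl2, 0 °C to rt; 1 M HCl
Reagents that add atoms: none
Why: C-acylation of the magnesium chelate of a β-keto ester by an acid chloride, where chelation by MgCl2 makes the central CH acidic enough for pyridine and directs the acyl group to carbon.

Step 5
Reactants: 10 prop-2-en-1-yl 2-acetyl-3-oxo-4-(2,3,5-trimethoxyphenyl)butanoate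
Product: 11 prop-2-en-1-yl 3-hydroxy-5,6,8-trimethoxy-1-methylnaphthalene-2-carboxylate
Conditions: MeSO3H, CH2Cl2, 0 °C to rt
Reagents that add atoms: none
Why: acid-mediated cyclodehydration (intramolecular Friedel–Crafts hydroxyalkylation, loss of water, enolisation) of a γ-aryl tricarbonyl compound, in which the protonated acetyl carbonyl is attacked by the only free ring position next to the side chain (para to one methoxy group, ortho to another), forming C1–C8a, and aromatisation to the naphthol drives the reaction.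

Step 6
Reactants: 11 prop-2-en-1-yl 3-hydroxy-5,6,8-trimethoxy-1-methylnaphthalene-2-carboxylate
Product: 12 prop-2-en-1-yl 3,5,6,8-tetramethoxy-1-methylnaphthalene-2-carboxylate
Conditions: MeI, K2CO3, DMF, 50 °C
Reagents that add atoms: iodomethane CI
Why: Williamson methylation of the ester-chelated naphthol, needed so that no free phenol can later trap the ketene.

Step 7
Reactants: 12 prop-2-en-1-yl 3,5,6,8-tetramethoxy-1-methylnaphthalene-2-carboxylate
Product: 13 3,5,6,8-tetramethoxy-1-methylnaphthalene-2-carboxylic acid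
Conditions: Pd(PPh3)4 (5 mol %), morpholine, THF, rt; then 1 M HCl
Reagents that add atoms: none
Why: Tsuji–Trost deallylation, in which zerovalent palladium ionises the ester at the unhindered allyl terminus, so the crowding around the carboxyl carbon (flanked by C1–CH3 and C3–OCH3) that would slow saponification plays no role.

Step 8
Reactants: 13 3,5,6,8-tetramethoxy-1-methylnaphthalene-2-carboxylic acid; 1 methyl 2-(3,5-dimethoxyphenyl)acetate (excess)
Product: 15 methyl 2-[3,5-dimethoxy-2-(3,5,6,8-tetramethoxy-1-methylnaphthalene-2-carbonyl)phenyl]acetate, via mixed anhydride 14 (not isolated)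
Conditions: (CF3CO)2O, CH2Cl2, 0 °C to rt
Reagents that add atoms: none
Why: Friedel–Crafts acylation through the mixed trifluoroacetic anhydride, in which the 2,6-disubstituted electron-rich aroyl group ionises readily to a linear acylium ion of low steric demand and arene 1 reacts at C2 as in step 1, giving a deactivated ketone that does not react further.

Step 9
Reactants: 15 methyl 2-[3,5-dimethoxy-2-(3,5,6,8-tetramethoxy-1-methylnaphthalene-2-carbonyl)phenyl]acetate
Product: 16 2-[3,5-dimethoxy-2-(3,5,6,8-tetramethoxy-1-methylnaphthalene-2-carbonyl)phenyl]acetic acid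
Conditions: LiOH, THF/H2O, rt; then 1 M HCl
Reagents that add atoms: lithium hydroxide [Li+].[OH-]
Why: saponification of an unhindered aliphatic methyl ester, the tetra-ortho-substituted diaryl ketone and the aryl methyl ethers being inert to hydroxide at room temperature.

Step 10
Reactants: 16 2-[3,5-dimethoxy-2-(3,5,6,8-tetramethoxy-1-methylnaphthalene-2-carbonyl)phenyl]acetic acid; 17 2,2,6-trimethyl-4H-1,3-dioxin-4-one
Product: 20 6-{3-[3,5-dimethoxy-2-(3,5,6,8-tetramethoxy-1-methylnaphthalene-2-carbonyl)phenyl]-2-oxopropyl}-2,2-dimethyl-4H-1,3-dioxin-4-one, via acyl imidazole 18 (not isolated), via lithium dienolate 19 (not isolated)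
Conditions: 16, 1,1'-carbonyldiimidazole, THF, rt; added to 17 (2.2 equiv) and LiN(SiMe3)2 (2.2 equiv), THF, −78 °C to −40 °C; aq. NH4Cl
Reagents that add atoms: none
Why: crossed Claisen-type γ-acylation of the lithium dienolate of the dioxinone by an acyl imidazole, forming C5''–C6'', with a second equivalent of dienolate absorbing the acidity of the product and the low temperature keeping proton abstraction from the arylacetyl CH2 slower than addition.

Step 11
Reactants: 20 6-{3-[3,5-dimethoxy-2-(3,5,6,8-tetramethoxy-1-methylnaphthalene-2-carbonyl)phenyl]-2-oxopropyl}-2,2-dimethyl-4H-1,3-dioxin-4-one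
Product: 22 6-{[3,5-dimethoxy-2-(3,5,6,8-tetramethoxy-1-methylnaphthalene-2-carbonyl)phenyl]methyl}-4-hydroxy-2H-pyran-2-one, via acylketene 21 (not isolated)
Conditions: toluene (0.01 M), 110 °C
Reagents that add atoms: none
Why: Thermal retro-[4+2] cycloreversion of the dioxinone ring expels acetone and leaves acylketene 21, the normal behaviour of 2,2-dimethyl-1,3-dioxin-4-ones above about 100 °C. The C6'' ketone, enolised towards C5'', adds through its oxygen (the future O1'') to the ketene carbon C2'', and a proton shift gives the 4-hydroxy-2-pyranone; the closest known reaction type is the thermolysis of 6-(2-oxoalkyl)dioxinones to 6-substituted 4-hydroxy-2-pyranones. The single ring closes as a six-membered O-acylation of the sp ketene carbon, best read as a 6π oxa-electrocyclisation of the dienol ketene. No stereocentre is formed. The step needs O- over C-capture and intra- over intermolecular capture of the ketene: the enol oxygen is the only nucleophile held in a six-membered array, attack by C7' would need the other enol and a carbocyclic Claisen-type closure, every phenol is a methyl ether, the hindered diaryl ketone cannot engage, and high dilution suppresses ketene dimerisation. Because no base is present, the acidic C7' methylene is never deprotonated, so aldol closure onto the diaryl ketone is avoided.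

Step 12
Reactants: 22 6-{[3,5-dimethoxy-2-(3,5,6,8-tetramethoxy-1-methylnaphthalene-2-carbonyl)phenyl]methyl}-4-hydroxy-2H-pyran-2-one
Product: 23 6-{[2-(3,6-dimethoxy-1-methyl-5,8-dioxo-5,8-dihydronaphthalene-2-carbonyl)-3,5-dimethoxyphenyl]methyl}-4-hydroxy-2H-pyran-2-one
Conditions: (NH4)2Ce(NO3)6 (2.5 equiv), MeCN/H2O, 0 °C
Reagents that add atoms: water O
Why: oxidative demethylation of a 1,4-dimethoxyarene by tetravalent cerium, ring A being the most easily oxidised π-system and the only one with a para-dioxygenated pair (C5/C8), while water delivers the quinone oxygens and the C6 methoxy group stays as a vinylogous ester.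

Step 13
Reactants: 23 6-{[2-(3,6-dimethoxy-1-methyl-5,8-dioxo-5,8-dihydronaphthalene-2-carbonyl)-3,5-dimethoxyphenyl]methyl}-4-hydroxy-2H-pyran-2-one
Product: 24 6-{[3,5-dihydroxy-2-(3,6-dihydroxy-1-methyl-5,8-dioxo-5,8-dihydronaphthalene-2-carbonyl)phenyl]methyl}-4-hydroxy-2H-pyran-2-one (CNP0141484.0)
Conditions: BBr3 (excess), CH2Cl2, −78 °C to rt; then H2O
Reagents that add atoms: none
Why: Lewis acid cleavage of aryl and vinylogous methyl ethers by BBr3, in which the two ethers ortho to the ketone and the quinone ether go first through chelated boron complexes, the C4' ether follows at room temperature, and the pyranone, ketone and quinone survive as borates until hydrolysis.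

**Compound list**

1 | methyl 2-(3,5-dimethoxyphenyl)acetate | COC(=O)Cc1cc(OC)cc(OC)c1 | starting material
2 | N-{[2,4-dimethoxy-6-(2-methoxy-2-oxoethyl)phenyl]methylidene}-N-methylmethanaminium chloride | COC(=O)Cc1cc(OC)cc(OC)c1C=[N+](C)C.[Cl-] | intermediate
3 | methyl 2-(2-formyl-3,5-dimethoxyphenyl)acetate | COC(=O)Cc1cc(OC)cc(OC)c1C=O | intermediate
4 | methyl 2-[2-(formyloxy)-3,5-dimethoxyphenyl]acetate | COC(=O)Cc1cc(OC)cc(OC)c1OC=O | intermediate
5 | methyl 2-(2-hydroxy-3,5-dimethoxyphenyl)acetate | COC(=O)Cc1cc(OC)cc(OC)c1O | intermediate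
6 | methyl 2-(2,3,5-trimethoxyphenyl)acetate | COC(=O)Cc1cc(OC)cc(OC)c1OC | intermediate
7 | 2-(2,3,5-trimethoxyphenyl)acetic acid | OC(=O)Cc1cc(OC)cc(OC)c1OC | intermediate
8 | prop-2-en-1-yl 3-oxobutanoate | CC(=O)CC(=O)OCC=C | starting material
9 | 2-(2,3,5-trimethoxyphenyl)acetyl chloride | ClC(=O)Cc1cc(OC)cc(OC)c1OC | intermediate
10 | prop-2-en-1-yl 2-acetyl-3-oxo-4-(2,3,5-trimethoxyphenyl)butanoate | CC(=O)C(C(=O)OCC=C)C(=O)Cc1cc(OC)cc(OC)c1OC | intermediate
11 | prop-2-en-1-yl 3-hydroxy-5,6,8-trimethoxy-1-methylnaphthalene-2-carboxylate | Cc1c(C(=O)OCC=C)c(O)cc2c1c(OC)cc(OC)c2OC | intermediate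
12 | prop-2-en-1-yl 3,5,6,8-tetramethoxy-1-methylnaphthalene-2-carboxylate | Cc1c(C(=O)OCC=C)c(OC)cc2c1c(OC)cc(OC)c2OC | intermediate
13 | 3,5,6,8-tetramethoxy-1-methylnaphthalene-2-carboxylic acid | Cc1c(C(=O)O)c(OC)cc2c1c(OC)cc(OC)c2OC | intermediate
14 | 3,5,6,8-tetramethoxy-1-methylnaphthalene-2-carboxylic trifluoroacetic anhydride | Cc1c(C(=O)OC(=O)C(F)(F)F)c(OC)cc2c1c(OC)cc(OC)c2OC | intermediate
15 | methyl 2-[3,5-dimethoxy-2-(3,5,6,8-tetramethoxy-1-methylnaphthalene-2-carbonyl)phenyl]acetate | Cc1c(C(=O)c3c(OC)cc(OC)cc3CC(=O)OC)c(OC)cc2c1c(OC)cc(OC)c2OC | intermediate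
16 | 2-[3,5-dimethoxy-2-(3,5,6,8-tetramethoxy-1-methylnaphthalene-2-carbonyl)phenyl]acetic acid | Cc1c(C(=O)c3c(OC)cc(OC)cc3CC(=O)O)c(OC)cc2c1c(OC)cc(OC)c2OC | intermediate
17 | 2,2,6-trimethyl-4H-1,3-dioxin-4-one | CC1=CC(=O)OC(C)(C)O1 | starting material
18 | 1-{2-[3,5-dimethoxy-2-(3,5,6,8-tetramethoxy-1-methylnaphthalene-2-carbonyl)phenyl]acetyl}-1H-imidazole | Cc1c(C(=O)c3c(OC)cc(OC)cc3CC(=O)n3ccnc3)c(OC)cc2c1c(OC)cc(OC)c2OC | intermediate
19 | lithium 2,2-dimethyl-6-methylidene-6H-1,3-dioxin-4-olate | C=C1C=C([O-])OC(C)(C)O1.[Li+] | intermediate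
20 | 6-{3-[3,5-dimethoxy-2-(3,5,6,8-tetramethoxy-1-methylnaphthalene-2-carbonyl)phenyl]-2-oxopropyl}-2,2-dimethyl-4H-1,3-dioxin-4-one | Cc1c(C(=O)c3c(OC)cc(OC)cc3CC(=O)CC3=CC(=O)OC(C)(C)O3)c(OC)cc2c1c(OC)cc(OC)c2OC | intermediate
21 | 6-[3,5-dimethoxy-2-(3,5,6,8-tetramethoxy-1-methylnaphthalene-2-carbonyl)phenyl]hex-1-ene-1,3,5-trione | Cc1c(C(=O)c3c(OC)cc(OC)cc3CC(=O)CC(=O)C=C=O)c(OC)cc2c1c(OC)cc(OC)c2OC | intermediate
22 | 6-{[3,5-dimethoxy-2-(3,5,6,8-tetramethoxy-1-methylnaphthalene-2-carbonyl)phenyl]methyl}-4-hydroxy-2H-pyran-2-one | Cc1c(C(=O)c3c(OC)cc(OC)cc3Cc3cc(O)cc(=O)o3)c(OC)cc2c1c(OC)cc(OC)c2OC | intermediate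
23 | 6-{[2-(3,6-dimethoxy-1-methyl-5,8-dioxo-5,8-dihydronaphthalene-2-carbonyl)-3,5-dimethoxyphenyl]methyl}-4-hydroxy-2H-pyran-2-one | Cc1c(C(=O)c3c(OC)cc(OC)cc3Cc3cc(O)cc(=O)o3)c(OC)cc2c1C(=O)C=C(OC)C2=O | intermediate
24 | 6-{[3,5-dihydroxy-2-(3,6-dihydroxy-1-methyl-5,8-dioxo-5,8-dihydronaphthalene-2-carbonyl)phenyl]methyl}-4-hydroxy-2H-pyran-2-one | Cc1c(C(=O)c2c(O)cc(O)cc2Cc2cc(O)cc(=O)o2)c(O)cc2c1C(=O)C=C(O)C2=O | target

**Count and risks**

Total step count: 13. Longest linear sequence: 13 steps (1 to 24); compound 1 re-enters unchanged at step 8 and compound 17 at step 10.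

Steps most likely to fail:

Step 8. Capture of the hindered acylium ion by arene 1 may be slow, so that protodecarboxylation of the electron-rich acid, trifluoroacetylation of the nucleophile or attack at C4 between the two methoxy groups take over. The fallback sets out from 13 and returns at 15 by an aryne acyl-alkylation. Acid 13 is converted with 1,1'-carbonyldiimidazole into 1-(3,5,6,8-tetramethoxy-1-methylnaphthalene-2-carbonyl)-1H-imidazole F1. Treatment with KO2CCH2CO2Me, MgCl2 and Et3N then gives, after decarboxylation, methyl 3-oxo-3-(3,5,6,8-tetramethoxy-1-methylnaphthalen-2-yl)propanoate F2. In parallel 3,5-dimethoxyphenol is brominated next to the hydroxyl (N-bromosuccinimide, CH2Cl2, −78 °C, any para isomer being separated) to 2-bromo-3,5-dimethoxyphenol F3. Silylation with hexamethyldisilazane gives (2-bromo-3,5-dimethoxyphenoxy)trimethylsilane F4. nBuLi followed by (CF3SO2)2O (bromine–lithium exchange, shift of silicon from oxygen to carbon, triflation) gives 3,5-dimethoxy-2-(trimethylsilyl)phenyl trifluoromethanesulfonate F5. CsF in MeCN at 80 °C should release 3,5-dimethoxybenzyne F6. The enolate of F2 adds at the aryne carbon remote from the flanking methoxy group, the aryl anion closes onto the ketone, and fragmentation of the four-membered alkoxide inserts the aryne into the C–C bond, giving 15 with the same substitution pattern.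

Step 10. Proton transfer from the doubly activated CH2 of acyl imidazole 18 to the dienolate (enolisation, ketene formation or closure onto the neighbouring aroyl carbonyl) may outrun C-acylation. The fallback sets out from 15 and returns at 20 through a non-basic aldol and an oxidation. Ester 15 is reduced with iBu2AlH in CH2Cl2 at −78 °C to 2-[3,5-dimethoxy-2-(3,5,6,8-tetramethoxy-1-methylnaphthalene-2-carbonyl)phenyl]acetaldehyde F7, the hindered diaryl ketone being expected to resist hydride. Dienolate 19 is silylated with Me3SiCl to [(2,2-dimethyl-6-methylidene-6H-1,3-dioxin-4-yl)oxy]trimethylsilane F8. A vinylogous Mukaiyama aldol addition of F8 to F7 with BF3·OEt2 in CH2Cl2 at −78 °C should give racemic 6-{3-[3,5-dimethoxy-2-(3,5,6,8-tetramethoxy-1-methylnaphthalene-2-carbonyl)phenyl]-2-hydroxypropyl}-2,2-dimethyl-4H-1,3-dioxin-4-one F9. Its carbinol centre is removed at once by Dess–Martin periodinane oxidation to 20.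

Step 12. Oxidation by tetravalent cerium may not stay on ring A: single-electron oxidation of the enolic hydroxypyranone or of the C7' methylene could lead to coupling or over-oxidation. The fallback sets out from 22 and returns at 23 by masking the enol. Acetylation (Ac2O, pyridine, 0 °C) gives 6-{[3,5-dimethoxy-2-(3,5,6,8-tetramethoxy-1-methylnaphthalene-2-carbonyl)phenyl]methyl}-2-oxo-2H-pyran-4-yl acetate F10, which no longer has an oxidisable enol. (NH4)2Ce(NO3)6 in MeCN/H2O at 0 °C should then give 6-{[2-(3,6-dimethoxy-1-methyl-5,8-dioxo-5,8-dihydronaphthalene-2-carbonyl)-3,5-dimethoxyphenyl]methyl}-2-oxo-2H-pyran-4-yl acetate F11. Brief K2CO3 in MeOH at 0 °C removes the enol acetate and gives 23.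

Further compounds
F1 | step 8 | 1-(3,5,6,8-tetramethoxy-1-methylnaphthalene-2-carbonyl)-1H-imidazole | Cc1c(C(=O)n3ccnc3)c(OC)cc2c1c(OC)cc(OC)c2OC
F2 | step 8 | methyl 3-oxo-3-(3,5,6,8-tetramethoxy-1-methylnaphthalen-2-yl)propanoate | Cc1c(C(=O)CC(=O)OC)c(OC)cc2c1c(OC)cc(OC)c2OC
F3 | step 8 | 2-bromo-3,5-dimethoxyphenol | COc1cc(O)c(Br)c(OC)c1
F4 | step 8 | (2-bromo-3,5-dimethoxyphenoxy)trimethylsilane | COc1cc(O[Si](C)(C)C)c(Br)c(OC)c1
F5 | step 8 | 3,5-dimethoxy-2-(trimethylsilyl)phenyl trifluoromethanesulfonate | COc1cc(OC)c([Si](C)(C)C)c(OS(=O)(=O)C(F)(F)F)c1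
F6 | step 8 | 3,5-dimethoxybenzyne (1,2-didehydro-3,5-dimethoxybenzene) | COC1=CC(OC)=CC#C1
F7 | step 10 | 2-[3,5-dimethoxy-2-(3,5,6,8-tetramethoxy-1-methylnaphthalene-2-carbonyl)phenyl]acetaldehyde | Cc1c(C(=O)c3c(OC)cc(OC)cc3CC=O)c(OC)cc2c1c(OC)cc(OC)c2OC
F8 | step 10 | [(2,2-dimethyl-6-methylidene-6H-1,3-dioxin-4-yl)oxy]trimethylsilane | C=C1C=C(O[Si](C)(C)C)OC(C)(C)O1
F9 | step 10 | 6-{3-[3,5-dimethoxy-2-(3,5,6,8-tetramethoxy-1-methylnaphthalene-2-carbonyl)phenyl]-2-hydroxypropyl}-2,2-dimethyl-4H-1,3-dioxin-4-one (racemic) | Cc1c(C(=O)c3c(OC)cc(OC)cc3CC(O)CC3=CC(=O)OC(C)(C)O3)c(OC)cc2c1c(OC)cc(OC)c2OC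
F10 | step 12 | 6-{[3,5-dimethoxy-2-(3,5,6,8-tetramethoxy-1-methylnaphthalene-2-carbonyl)phenyl]methyl}-2-oxo-2H-pyran-4-yl acetate | Cc1c(C(=O)c3c(OC)cc(OC)cc3Cc3cc(OC(C)=O)cc(=O)o3)c(OC)cc2c1c(OC)cc(OC)c2OC
F11 | step 12 | 6-{[2-(3,6-dimethoxy-1-methyl-5,8-dioxo-5,8-dihydronaphthalene-2-carbonyl)-3,5-dimethoxyphenyl]methyl}-2-oxo-2H-pyran-4-yl acetate | Cc1c(C(=O)c3c(OC)cc(OC)cc3Cc3cc(OC(C)=O)cc(=O)o3)c(OC)cc2c1C(=O)C=C(OC)C2=O
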